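**Retrosynthetic overview**
1. Target 26 ⇐ desilylation and Lindlar semi-hydrogenation of bis-ynoate 24; the two Z-enoates are revealed last.
2. 24 ⇐ light-driven double conjugate C-alkylation of (S)-6-methyl-dihydropyran-2,4-dione 22 by two molecules of the 14-membered enedione–ynoate macrodiolide 17; this forms both C–C bonds at the quaternary carbon.
3. 17 ⇐ Shiina macrolactonisation (O1–C2) of seco acid 16 ⇐ Horner–Wadsworth–Emmons reaction of ketophosphonate ester 13 with glyoxylic acid ⇐ Steglich union of ynoic acid 8 and hydroxy ketophosphonate 12.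
4. 8 ⇐ Felkin addition of lithiated ethyl propiolate to (S)-lactaldehyde silyl ether; 12 ⇐ (S)-propylene oxide and a ketophosphonate dianion; 22 ⇐ ethyl (S)-3-hydroxybutanoate and tert-butyl acetate.
5. Ring order: six-membered keto lactone and 14-membered diolide are made separately, then two diolide rings are attached to the keto lactone.

Assumption: the target is taken exactly as drawn (both enoates Z; S at every CH(CH3)–O carbon; R at both carbinol carbons and at both ring carbons bonded to the quaternary carbon, which carries two identical arms and is not a stereocentre). Ethyl (S)-lactate, (S)-propylene oxide and ethyl (S)-3-hydroxybutanoate are taken as cheap commercial single enantiomers.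

**Step 1**
Reactants: 1 ethyl (S)-lactate
Product: 2 ethyl (2S)-2-(triethylsilyloxy)propanoate
Conditions: Et3SiCl, imidazole, DMF, 0 °C to rt
Reagents that add atoms: chlorotriethylsilane, CC[Si](CC)(CC)Cl
Why: Standard silyl ether formation on a secondary alcohol; the lactate centre (future C14, S) is not touched.

**Step 2**
Reactants: 2 ethyl (2S)-2-(triethylsilyloxy)propanoate
Product: 3 (2S)-2-(triethylsilyloxy)propanal
Conditions: i-Bu2AlH, CH2Cl2, −78 °C; aq. Rochelle salt; used crude
Reagents that add atoms: none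
Why: Low-temperature DIBAL half-reduction stops at the aldehyde through the stable tetrahedral aluminium hemiacetal, without epimerisation at −78 °C.

**Step 3**
Reactants: 3 (2S)-2-(triethylsilyloxy)propanal; 4 ethyl propiolate
Product: 6 ethyl (4R,5S)-4-hydroxy-5-(triethylsilyloxy)hex-2-ynoate, via lithium ethyl propiolate 5 (not isolated)
Conditions: 4, LiN(SiMe3)2, THF, −90 °C, 20 min; then 3, −90 °C, 1 h; AcOH quench at −90 °C
Reagents that add atoms: none
Why: Felkin–Anh addition of the lithium acetylide to the α-silyloxy aldehyde (non-chelating silyl ether) gives the anti (4R,5S) propargylic alcohol, expected about 5:1, and the minor 4S epimer is removed by chromatography.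

**Step 4**
Reactants: 6 ethyl (4R,5S)-4-hydroxy-5-(triethylsilyloxy)hex-2-ynoate
Product: 8 (4R,5S)-4-(tert-butyldimethylsilyloxy)-5-(triethylsilyloxy)hex-2-ynoic acid, via bis-silyl ethyl ester 7 (not isolated)
Conditions: t-BuMe2SiCl, imidazole, DMF, rt; then THF–H2O, LiOH·H2O, 0 °C, 1 h; cold 0.5 M HCl to pH 4
Reagents that add atoms: tert-butyldimethylsilyl chloride, CC(C)(C)[Si](C)(C)Cl; lithium hydroxide, [Li+].[OH-]
Why: Imidazole-promoted silylation of the propargylic alcohol followed by fast saponification of the activated ynoate ester; the triethylsilyl ether survives cold hydroxide and the brief pH 4 work-up.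

**Step 5**
Reactants: 9 (S)-propylene oxide; 10 dimethyl (2-oxopropyl)phosphonate
Product: 12 dimethyl [(5S)-5-hydroxy-2-oxohexyl]phosphonate, via phosphonate dianion 11 (not isolated)
Conditions: 10, NaH, THF, 0 °C; n-BuLi, 0 °C; then 9, 0 °C to rt; AcOH quench
Reagents that add atoms: none
Why: γ-Alkylation of the β-ketophosphonate dianion by SN2 opening of the epoxide at its CH2 terminus, which leaves the stereocentre (future C8, S) untouched.

**Step 6**
Reactants: 8 (4R,5S)-4-(tert-butyldimethylsilyloxy)-5-(triethylsilyloxy)hex-2-ynoic acid; 12 dimethyl [(5S)-5-hydroxy-2-oxohexyl]phosphonate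
Product: 13 (2S)-6-(dimethoxyphosphoryl)-5-oxohexan-2-yl (4R,5S)-4-(tert-butyldimethylsilyloxy)-5-(triethylsilyloxy)hex-2-ynoate
Conditions: DCC, DMAP (10 mol%), CH2Cl2, −20 to 0 °C
Reagents that add atoms: none
Why: Steglich esterification of a 2-alkynoic acid by acyl transfer, so the carbinol centre of 12 is retained.

**Step 7**
Reactants: 13 (2S)-6-(dimethoxyphosphoryl)-5-oxohexan-2-yl (4R,5S)-4-(tert-butyldimethylsilyloxy)-5-(triethylsilyloxy)hex-2-ynoate; 14 glyoxylic acid monohydrate
Product: 16 (2E,7S)-7-{[(4R,5S)-4-(tert-butyldimethylsilyloxy)-5-hydroxyhex-2-ynoyl]oxy}-4-oxooct-2-enoic acid, via silyl-protected enedione acid 15 (not isolated)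
Conditions: 14, LiCl, i-Pr2NEt, MeCN, 0 °C to rt; then 1 M aq. HCl–THF (1:4), 0 °C, 30 min
Reagents that add atoms: none
Why: Masamune–Roush Horner–Wadsworth–Emmons olefination with glyoxylic acid gives the (E)-4-oxo-2-enoic acid, and brief dilute acid then cleaves the triethylsilyl ether far faster than the tert-butyldimethylsilyl ether; the linear alkyne prevents the freed 5-hydroxyl from lactonising onto the ynoate.

**Step 8**
Reactants: 16 (2E,7S)-7-{[(4R,5S)-4-(tert-butyldimethylsilyloxy)-5-hydroxyhex-2-ynoyl]oxy}-4-oxooct-2-enoic acid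
Product: 17 (3E,8S,13R,14S)-13-(tert-butyldimethylsilyloxy)-8,14-dimethyl-1,9-dioxacyclotetradec-3-en-11-yne-2,5,10-trione
Conditions: 2-methyl-6-nitrobenzoic anhydride (MNBA), DMAP, CH2Cl2 (1 mM), rt, syringe-pump addition of 16 over 12 h
Reagents that add atoms: none
Why: Shiina macrolactonisation through the mixed anhydride under high dilution closes the 14-membered diolide at room temperature without touching any stereocentre.

**Step 9**
Reactants: 18 ethyl (3S)-3-hydroxybutanoate; 19 tert-butyl acetate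
Product: 21 tert-butyl (5S)-5-hydroxy-3-oxohexanoate, via lithium enolate of tert-butyl acetate 20 (not isolated)
Conditions: 19 (4 equiv), LiN(i-Pr)2 (4 equiv), THF, −78 °C; then 18, −78 to −20 °C; AcOH quench
Reagents that add atoms: none
Why: Crossed Claisen condensation of excess ester enolate onto the β-alkoxide ester gives the δ-hydroxy-β-keto ester with the stereocentre untouched.

**Step 10**
Reactants: 21 tert-butyl (5S)-5-hydroxy-3-oxohexanoate
Product: 22 (6S)-6-methyldihydro-2H-pyran-2,4(3H)-dione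
Conditions: CF3CO2H, CH2Cl2, rt
Reagents that add atoms: none
Why: Acidolysis of the tert-butyl ester with concomitant δ-lactonisation gives the six-membered β-keto lactone with retention at C6.

**Step 11**
Reactants: 17 (3E,8S,13R,14S)-13-(tert-butyldimethylsilyloxy)-8,14-dimethyl-1,9-dioxacyclotetradec-3-en-11-yne-2,5,10-trione (2.2 equiv); 22 (6S)-6-methyldihydro-2H-pyran-2,4(3H)-dione
Product: 24 (6S)-6-methyl-3,3-bis[(3R,8S,13R,14S)-13-(tert-butyldimethylsilyloxy)-8,14-dimethyl-2,5,10-trioxo-1,9-dioxacyclotetradec-11-yn-3-yl]dihydro-2H-pyran-2,4(3H)-dione, via mono-adduct enol 23 (not isolated)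
Conditions: 2,4,5,6-tetrakis(carbazol-9-yl)isophthalonitrile (4CzIPN, 2 mol%), 2,6-lutidine (0.5 equiv), degassed MeCN, 456 nm LEDs, 10 °C
Reagents that add atoms: none
Why: Proposed new method: a light-driven, redox-neutral radical conjugate C-alkylation in which excited 4CzIPN oxidises the lutidinium enolate of 22 (and then of 23) to its C3 radical while the reduced photocatalyst (about −1.2 V) passes the electron to the enedione of 17, so that the electrophilic dicarbonyl radical and the persistent enedione radical anion combine at macrolide carbon C3 (β to the ketone, largest spin density) and protonation gives the ketone; the early transition state of this coupling should tolerate the congestion of the quaternary centre that makes the second two-electron Michael addition slow and reversible, each new C3 centre is expected (not proven) to be R through coupling on the outer face of the 14-membered ring held by the bought 8S and 14S centres, and the ynoates are neither reduced nor sensitised at this wavelength; closest known reaction types are the base-catalysed Michael addition of cyclic 1,3-diones to enediones and photoredox radical–radical-anion cross-coupling.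

**Step 12**
Reactants: 24 (6S)-6-methyl-3,3-bis[(3R,8S,13R,14S)-13-(tert-butyldimethylsilyloxy)-8,14-dimethyl-2,5,10-trioxo-1,9-dioxacyclotetradec-11-yn-3-yl]dihydro-2H-pyran-2,4(3H)-dione
Product: 25 (6S)-6-methyl-3,3-bis[(3R,8S,11Z,13R,14S)-13-(tert-butyldimethylsilyloxy)-8,14-dimethyl-2,5,10-trioxo-1,9-dioxacyclotetradec-11-en-3-yl]dihydro-2H-pyran-2,4(3H)-dione
Conditions: H2 (1 atm), Pd/CaCO3 poisoned with Pb(OAc)2 (Lindlar catalyst), quinoline, EtOAc, rt
Reagents that add atoms: none
Why: Lindlar semi-hydrogenation (syn addition of hydrogen) converts both ynoates into Z-enoates; the enedione alkenes are already consumed, so nothing else is reducible.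

**Step 13**
Reactants: 25 (6S)-6-methyl-3,3-bis[(3R,8S,11Z,13R,14S)-13-(tert-butyldimethylsilyloxy)-8,14-dimethyl-2,5,10-trioxo-1,9-dioxacyclotetradec-11-en-3-yl]dihydro-2H-pyran-2,4(3H)-dione
Product: 26 (6S)-3,3-bis[(3R,8S,11Z,13R,14S)-13-hydroxy-8,14-dimethyl-2,5,10-trioxo-1,9-dioxacyclotetradec-11-en-3-yl]-6-methyldihydro-2H-pyran-2,4(3H)-dione (CNP0083691.2)
Conditions: HF·pyridine, pyridine, THF, 0 °C to rt
Reagents that add atoms: none
Why: Buffered fluoride desilylation removes both secondary silyl ethers under non-basic, non-nucleophilic conditions that spare the non-enolisable β-keto lactone and limit translactonisation of the Z-γ-hydroxy enoates.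

**Compound list**
1 | ethyl (S)-lactate | C[C@H](O)C(=O)OCC | starting material
2 | ethyl (2S)-2-(triethylsilyloxy)propanoate | C[C@H](O[Si](CC)(CC)CC)C(=O)OCC | intermediate
3 | (2S)-2-(triethylsilyloxy)propanal | C[C@H](O[Si](CC)(CC)CC)C=O | intermediate
4 | ethyl propiolate | C#CC(=O)OCC | starting material
5 | lithium ethyl propiolate (lithium acetylide of 4) | [Li+].[C-]#CC(=O)OCC | intermediate (not isolated)
6 | ethyl (4R,5S)-4-hydroxy-5-(triethylsilyloxy)hex-2-ynoate | C[C@H](O[Si](CC)(CC)CC)[C@H](O)C#CC(=O)OCC | intermediate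
7 | ethyl (4R,5S)-4-(tert-butyldimethylsilyloxy)-5-(triethylsilyloxy)hex-2-ynoate | C[C@H](O[Si](CC)(CC)CC)[C@H](O[Si](C)(C)C(C)(C)C)C#CC(=O)OCC | intermediate (not isolated)
8 | (4R,5S)-4-(tert-butyldimethylsilyloxy)-5-(triethylsilyloxy)hex-2-ynoic acid | C[C@H](O[Si](CC)(CC)CC)[C@H](O[Si](C)(C)C(C)(C)C)C#CC(=O)O | intermediate
9 | (S)-propylene oxide | C[C@H]1CO1 | starting material
10 | dimethyl (2-oxopropyl)phosphonate | CC(=O)CP(=O)(OC)OC | starting material
11 | sodium lithium dianion of 10 | [Na+].[Li+].[CH2-]C(=O)[CH-]P(=O)(OC)OC | intermediate (not isolated)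
12 | dimethyl [(5S)-5-hydroxy-2-oxohexyl]phosphonate | C[C@H](O)CCC(=O)CP(=O)(OC)OC | intermediate
13 | (2S)-6-(dimethoxyphosphoryl)-5-oxohexan-2-yl (4R,5S)-4-(tert-butyldimethylsilyloxy)-5-(triethylsilyloxy)hex-2-ynoate | C[C@H](O[Si](CC)(CC)CC)[C@H](O[Si](C)(C)C(C)(C)C)C#CC(=O)O[C@@H](C)CCC(=O)CP(=O)(OC)OC | intermediate
14 | glyoxylic acid monohydrate | OC(O)C(=O)O | starting material
15 | (2E,7S)-7-{[(4R,5S)-4-(tert-butyldimethylsilyloxy)-5-(triethylsilyloxy)hex-2-ynoyl]oxy}-4-oxooct-2-enoic acid | C[C@H](O[Si](CC)(CC)CC)[C@H](O[Si](C)(C)C(C)(C)C)C#CC(=O)O[C@@H](C)CCC(=O)/C=C/C(=O)O | intermediate (not isolated)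
16 | (2E,7S)-7-{[(4R,5S)-4-(tert-butyldimethylsilyloxy)-5-hydroxyhex-2-ynoyl]oxy}-4-oxooct-2-enoic acid | C[C@H](O)[C@H](O[Si](C)(C)C(C)(C)C)C#CC(=O)O[C@@H](C)CCC(=O)/C=C/C(=O)O | intermediate
17 | (3E,8S,13R,14S)-13-(tert-butyldimethylsilyloxy)-8,14-dimethyl-1,9-dioxacyclotetradec-3-en-11-yne-2,5,10-trione | C[C@@H]1OC(=O)/C=C/C(=O)CC[C@H](C)OC(=O)C#C[C@H]1O[Si](C)(C)C(C)(C)C | intermediate
18 | ethyl (3S)-3-hydroxybutanoate | C[C@H](O)CC(=O)OCC | starting material
19 | tert-butyl acetate | CC(=O)OC(C)(C)C | starting material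
20 | lithium enolate of tert-butyl acetate | [Li+].[CH2-]C(=O)OC(C)(C)C | intermediate (not isolated)
21 | tert-butyl (5S)-5-hydroxy-3-oxohexanoate | C[C@H](O)CC(=O)CC(=O)OC(C)(C)C | intermediate
22 | (6S)-6-methyldihydro-2H-pyran-2,4(3H)-dione | C[C@H]1CC(=O)CC(=O)O1 | intermediate
23 | (6S)-4-hydroxy-6-methyl-3-[(3R,8S,13R,14S)-13-(tert-butyldimethylsilyloxy)-8,14-dimethyl-2,5,10-trioxo-1,9-dioxacyclotetradec-11-yn-3-yl]-5,6-dihydro-2H-pyran-2-one (mono-adduct, enol form) | C[C@@H]1OC(=O)[C@@H](C2=C(O)C[C@H](C)OC2=O)CC(=O)CC[C@H](C)OC(=O)C#C[C@H]1O[Si](C)(C)C(C)(C)C | intermediate (not isolated)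
24 | (6S)-6-methyl-3,3-bis[(3R,8S,13R,14S)-13-(tert-butyldimethylsilyloxy)-8,14-dimethyl-2,5,10-trioxo-1,9-dioxacyclotetradec-11-yn-3-yl]dihydro-2H-pyran-2,4(3H)-dione | C[C@@H]1OC(=O)[C@@H](C2([C@H]3CC(=O)CC[C@H](C)OC(=O)C#C[C@@H](O[Si](C)(C)C(C)(C)C)[C@H](C)OC3=O)C(=O)C[C@H](C)OC2=O)CC(=O)CC[C@H](C)OC(=O)C#C[C@H]1O[Si](C)(C)C(C)(C)C | intermediate
25 | (6S)-6-methyl-3,3-bis[(3R,8S,11Z,13R,14S)-13-(tert-butyldimethylsilyloxy)-8,14-dimethyl-2,5,10-trioxo-1,9-dioxacyclotetradec-11-en-3-yl]dihydro-2H-pyran-2,4(3H)-dione | C[C@@H]1OC(=O)[C@@H](C2([C@H]3CC(=O)CC[C@H](C)OC(=O)/C=C\[C@@H](O[Si](C)(C)C(C)(C)C)[C@H](C)OC3=O)C(=O)C[C@H](C)OC2=O)CC(=O)CC[C@H](C)OC(=O)/C=C\[C@H]1O[Si](C)(C)C(C)(C)C | intermediate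
26 | (6S)-3,3-bis[(3R,8S,11Z,13R,14S)-13-hydroxy-8,14-dimethyl-2,5,10-trioxo-1,9-dioxacyclotetradec-11-en-3-yl]-6-methyldihydro-2H-pyran-2,4(3H)-dione | C[C@@H]1OC(=O)[C@@H](C2([C@H]3CC(=O)CC[C@H](C)OC(=O)/C=C\[C@@H](O)[C@H](C)OC3=O)C(=O)C[C@H](C)OC2=O)CC(=O)CC[C@H](C)OC(=O)/C=C\[C@H]1O | target

**Totals**
Total steps: 13. Longest linear sequence: 10 steps (1, 2, 3, 4, 6, 7, 8, 11, 12, 13).

**Steps most likely to fail**

Step 11 (proposed new photochemical double C-alkylation; risks are a stalled second coupling and the wrong facial outcome at C3). The fallback uses known two-electron chemistry, sets out from 17 and 22 and comes back at 24. Triethylamine-catalysed Michael addition of 22 to one equivalent of 17 in THF at rt gives the mono-adduct 23, now isolated. A second Michael addition of 23 to another equivalent of 17 is then catalysed by FeCl3·6H2O (trivalent iron chelate of the 1,3-dicarbonyl, 5 mol%, CH2Cl2, rt), conditions known to build quaternary carbons from 2-substituted 1,3-dicarbonyls. Retro-Michael/Michael equilibration under these conditions gives the thermodynamic C3 configuration. This fallback makes no compound outside the list (F0).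

Step 8 (macrolactonisation; risks are DMAP addition to the activated enedione acid, silyl migration and strain from the alkyne in the ring). The fallback closes the ring by C=C formation instead, sets out from 13 and comes back at 17. Selective removal of the triethylsilyl ether (PPTS, MeOH, 0 °C) gives (2S)-6-(dimethoxyphosphoryl)-5-oxohexan-2-yl (4R,5S)-4-(tert-butyldimethylsilyloxy)-5-hydroxyhex-2-ynoate F1. Acryloyl chloride and i-Pr2NEt (CH2Cl2, −20 °C) give the C5 acrylate ester F2. Lemieux–Johnson cleavage of the acrylate alkene (OsO4 cat., NaIO4, 2,6-lutidine, dioxane–water), which the alkyne tolerates, gives the glyoxylate ester F3. An intramolecular Masamune–Roush Horner–Wadsworth–Emmons reaction (LiCl, i-Pr2NEt, MeCN, 2 mM, rt) then forms C3=C4 and delivers 17.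

Step 13 (final desilylation; risk is acid-promoted translactonisation of the Z-γ-hydroxy enoates to butenolides). The fallback reverses the order of the last two operations, sets out from 24 and comes back at 26. HF·pyridine on 24 gives (6S)-3,3-bis[(3R,8S,13R,14S)-13-hydroxy-8,14-dimethyl-2,5,10-trioxo-1,9-dioxacyclotetradec-11-yn-3-yl]-6-methyldihydro-2H-pyran-2,4(3H)-dione F4, in which the alkyne geometry makes lactonisation impossible. Lindlar semi-hydrogenation (H2, Pd/CaCO3 poisoned with Pb(OAc)2, quinoline, EtOAc) is then the last, neutral step and gives 26 directly.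

**Further compounds**
F1 | step 8 | (2S)-6-(dimethoxyphosphoryl)-5-oxohexan-2-yl (4R,5S)-4-(tert-butyldimethylsilyloxy)-5-hydroxyhex-2-ynoate | C[C@H](O)[C@H](O[Si](C)(C)C(C)(C)C)C#CC(=O)O[C@@H](C)CCC(=O)CP(=O)(OC)OC
F2 | step 8 | (2S)-6-(dimethoxyphosphoryl)-5-oxohexan-2-yl (4R,5S)-5-(acryloyloxy)-4-(tert-butyldimethylsilyloxy)hex-2-ynoate | C=CC(=O)O[C@@H](C)[C@H](O[Si](C)(C)C(C)(C)C)C#CC(=O)O[C@@H](C)CCC(=O)CP(=O)(OC)OC
F3 | step 8 | (2S)-6-(dimethoxyphosphoryl)-5-oxohexan-2-yl (4R,5S)-4-(tert-butyldimethylsilyloxy)-5-(2-oxoacetoxy)hex-2-ynoate | O=CC(=O)O[C@@H](C)[C@H](O[Si](C)(C)C(C)(C)C)C#CC(=O)O[C@@H](C)CCC(=O)CP(=O)(OC)OC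
F0 | step 11 | none | none
F4 | step 13 | (6S)-3,3-bis[(3R,8S,13R,14S)-13-hydroxy-8,14-dimethyl-2,5,10-trioxo-1,9-dioxacyclotetradec-11-yn-3-yl]-6-methyldihydro-2H-pyran-2,4(3H)-dione | C[C@@H]1OC(=O)[C@@H](C2([C@H]3CC(=O)CC[C@H](C)OC(=O)C#C[C@@H](O)[C@H](C)OC3=O)C(=O)C[C@H](C)OC2=O)CC(=O)CC[C@H](C)OC(=O)C#C[C@H]1O
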